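Slowness was my way in: in the teal run D took until 5.00 min to reach 90.0%, so I asked where the climb ends in the new flask, then how long it takes.

| flask | X | Z | Q | remark | time |
|---|---|---|---|---|---|
| teal | 0.025 M | 0.055 M | 0.025 M | run made earlier |  |
| amber | 0.10 M | 0.055 M | 0.025 M | run made earlier |  |
| grey | 0.050 M | 0.11 M | 0.025 M | run made earlier |  |
| flask | 0.050 M | 0.0550 M | 0.0250 M |  | 40 min |

| run | time / min | D / % |
|---|---|---|
| teal | 0.500 | 57.1 |
| teal | 1.00 | 74.4 |
| teal | 2.00 | 85.6 |
| teal | 5.00 | 90.0 |
| teal | 10.0 | 89.6 |
| teal | 20.0 | 89.4 |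
| teal | 50.0 | 89.0 |
| amber | 0.500 | 20.0 |
| amber | 1.00 | 16.6 |
| amber | 2.00 | 12.4 |
| amber | 5.00 | 6.0 |
| amber | 10.0 | 2.4 |
| amber | 20.0 | 0.7 |
| amber | 50.0 | 1.0 |
| grey | 0.500 | 47.6 |
| grey | 1.50 | 46.8 |
| grey | 5.00 | 46.5 |
| grey | 15.0 | 46.3 |
| grey | 50.0 | 46.4 |

(readings scatter by 0.5 percentage points)

* time up to 40 min at which D stands highest
* the amount of D, in percent of the X charged, at that time

- the earlier runs were read with a standard deviation of 0.5 percentage points

I built the flask up one process at a time. With the main step alone, X and Z giving D one to one, Z covers X at 1.10 to one, so that step by itself put the ceiling for D at the X charged.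

Next I added Q. The late readings were 0.0224 M of D in the teal run and 0.0232 M in the grey run, with the same Q but twice the X and twice the Z. I therefore read Q as the limiting reagent and took from the teal run the Q yield, the D formed per Q charged:

Q yield = [D] / [Q] charged = 0.900

[D] / [X] charged in this flask = Q yield × [Q] / [X] = 45.0%

Last came the loss: in the amber run, with X charged beyond Z, D fell from 20.0% to 0.7%. I expected it to lower D after the peak, so the peak had to be caught early.

For the speed, I treated the first teal reading as if Z held at its charge, roughly pseudo-first-order in X, which gave a rough k = 36.6 L mol⁻¹ min⁻¹. In this flask X and Z are nearly equal, so my estimate of the time for X to fall by Q yield × [Q] was: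

t = Q yield × [Q] / (k × [X] charged × ([X] charged − Q yield × [Q])) = 0.447 min

The forecast gave 45% at 1.5 min: “Either way the maximum comes early”.

The flask gave 44.5% at 0.775 min, and 39.4% at 40.0 min.

    X + Z → G (k = 0.787 L mol⁻¹ s⁻¹)
    Q + G → D (k = 18.0 L mol⁻¹ s⁻¹)
    G → E (k = 0.00200 s⁻¹)
    X + D → J (k = 0.147 L mol⁻¹ s⁻¹)

The peak came later than my 0.447 min, but its Q yield was 0.890 against my 0.900. At the best time in this flask Q stood at 1.18% of its charge, and the using up of Q was the largest single effect on the peak: the same run without it reached 72.8% instead of 44.5%.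

In a flask like this one but with 0.20 M of X, the Q yield gives 11.2%. The computed peak there was 9.97%.

The runs come from a simulation on assumed constants, noise included.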